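**Assumption (one line):** 2,5-bis(hydroxymethyl)furan (the bulk HMF-derived furan) is taken as commercial; atoms are numbered as in cyclopenta[c]pyran (C1, O2, C3, C4, C4a, C5, C6, C7, C7a), and the lactol OH in 10–14 is an equilibrating anomeric mixture fixed only in the last step.

## Retrosynthetic overview

1. Target 16 ⇐ O-1/O-6 bis-isovalerylation of 14 ⇐ primary-selective bis-acetylation of pentaol lactol 12 ⇐ keto-ester lactol 10 (C6 ketone reduction sets C6; ester reduction gives the 4-CH2OH).
2. Pyran ring (formed second): 10 ⇐ acid unmasking of the masked 1,5-dialdehyde 9 (two dimethyl acetals), closing O2–C1 as a lactol.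
3. C4a–C4 bond and the C6 oxygen: 9 ⇐ Babler–Dauben 1,3-oxidative transposition of 8 ⇐ ester-enolate 1,2-addition to enone 6; C7a–C1 bond ⇐ α′-dimethoxymethylation of 4.
4. Cyclopentane ring (formed first, carrying the C7 carbinol stereocentre): 2 ⇐ enantioselective, desymmetrising Piancatelli rearrangement that dearomatises the C2v-symmetric furan 1.

## Route

**Step 1**
Reactants: 1, 2,5-bis(hydroxymethyl)furan
Product: 2, (S)-4-hydroxy-4-(hydroxymethyl)cyclopent-2-en-1-one
Conditions: IDPi (confined imidodiphosphorimidate Brønsted acid, 3 mol %; the enantiomer that gives (S)-2), H2O (2 equiv), CHCl3, 40 °C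
Reagents that add atoms: water, O (supplies the tertiary OH oxygen; net isomerisation)
Why: Proposed new method: ionisation of either equivalent CH2OH arm gives the furfuryl oxocarbenium, water adds at the distal furan carbon, and ring-opening gives a 1,4-dihydroxypentadienyl cation whose 4π-conrotatory closure (Piancatelli rearrangement; the uncatalysed racemic 1 → rac-2 reaction in hot water is known) is steered by the chiral counter-anion, so aromaticity and symmetry are broken together and the C(OH)(CH2OH) centre is set as S; the closest known reaction types are chiral-phosphoric-acid aza-Piancatelli rearrangements and IDPi-catalysed asymmetric Nazarov electrocyclisations.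

**Step 2**
Reactants: 2; 3, 2,2-dimethoxypropane
Product: 4, (5S)-2,2-dimethyl-1,3-dioxaspiro[4.4]non-8-en-7-one (acetonide of 2)
Conditions: Me2C(OMe)2, PPTS (cat.), acetone, rt
Reagents that add atoms: 2,2-dimethoxypropane, COC(C)(C)OC
Why: Acid-catalysed transketalisation ties the tertiary/primary 1,2-diol into a dioxolane, masking both OH groups for the enolate and oxidation steps without touching the stereocentre.

**Step 3**
Reactants: 4; 5, trimethyl orthoformate
Product: 6, (5R,6S)-6-(dimethoxymethyl)-2,2-dimethyl-1,3-dioxaspiro[4.4]non-8-en-7-one (CH(OMe)2 cis to the spiro C–O bond, trans to the dioxolane CH2)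
Conditions: LDA, TMSCl, THF, −78 °C; then HC(OMe)3, BF3·OEt2, CH2Cl2, −78 °C
Reagents that add atoms: trimethyl orthoformate, COC(OC)OC
Why: Kinetic α′-deprotonation gives the cross-conjugated silyl dienol ether, which adds Mukaiyama-style to the dimethoxycarbenium ion; attack anti to the dioxolane CH2 places the new C1 carbon cis to the spiro oxygen, and this epimerisable centre should also favour that isomer at equilibrium.

**Step 4**
Reactants: 6; 7, methyl 3,3-dimethoxypropanoate
Product: 8, methyl 2-[6-(dimethoxymethyl)-7-hydroxy-2,2-dimethyl-1,3-dioxaspiro[4.4]non-8-en-7-yl]-3,3-dimethoxypropanoate (ring centres as in 6; mixture at the two new centres)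
Conditions: 7, LDA, THF, −78 °C; CeCl3; then 6, −78 °C, cold quench
Reagents that add atoms: methyl 3,3-dimethoxypropanoate, COC(=O)CC(OC)OC
Why: The hard Li/Ce ester enolate adds 1,2 to the enone carbonyl (aldol addition, cerium suppressing enolisation), forming the C4a–C4 bond; both new stereocentres become sp2 later, so their configuration is irrelevant.

**Step 5**
Reactants: 8
Product: 9, methyl 2-[6-(dimethoxymethyl)-2,2-dimethyl-9-oxo-1,3-dioxaspiro[4.4]non-7-en-7-yl]-3,3-dimethoxypropanoate
Conditions: PCC, NaOAc, 4 Å MS, CH2Cl2, rt
Reagents that add atoms: none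
Why: Babler–Dauben oxidative 1,3-transposition: the chromate ester of the tertiary allylic alcohol undergoes [3,3] shift to the only allylic terminus and is oxidised, giving the C4a=C5 alkene and the C6 ketone; the ketal-protected carbinol cannot compete.

**Step 6**
Reactants: 9
Product: 10, methyl (7R,7aS)-1,7-dihydroxy-7-(hydroxymethyl)-6-oxo-1,6,7,7a-tetrahydrocyclopenta[c]pyran-4-carboxylate
Conditions: TFA/H2O/THF (1:1:3), 0 °C → rt
Reagents that add atoms: water, O (lactol OH and ring oxygen arise from acetal hydrolysis)
Why: Hydrolysis of both acetals and the acetonide frees the 1,5-dialdehyde; the C3 formyl group enolises into conjugation with the ester and dienone and its enol oxygen closes onto the C1 aldehyde (lactolisation, as in iridoid aglycones), while C7a, epimerisable through the open aldehyde, is expected to settle with C1 cis to the small 7-OH (H-7a cis to CH2OH).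

**Step 7**
Reactants: 10
Product: 11, methyl (6S,7R,7aS)-1,6,7-trihydroxy-7-(hydroxymethyl)-1,6,7,7a-tetrahydrocyclopenta[c]pyran-4-carboxylate
Conditions: NaBH4, CeCl3·7H2O, MeOH, −78 °C
Reagents that add atoms: none
Why: Luche 1,2-reduction; the Ce-chelated α-hydroxy ketone is attacked on the face anti to the 7-CH2OH group (the face of the 7-OH), giving the 6,7-trans diol (6S), and the lactol and ester survive at −78 °C.

**Step 8**
Reactants: 11
Product: 12, (6S,7R,7aS)-4,7-bis(hydroxymethyl)-1,6,7,7a-tetrahydrocyclopenta[c]pyran-1,6,7-triol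
Conditions: BSA, CH2Cl2, rt; then DIBAL-H, −78 → −40 °C; MeOH, aq. Rochelle salt/citric acid buffer
Reagents that add atoms: none
Why: Transient O-silylation turns the lactol into a TMS acetal (blocking ring-opening and over-reduction), DIBAL then reduces the β-alkoxyacrylate ester 1,2 to the allylic alcohol, and buffered methanolysis removes the TMS groups.

**Step 9**
Reactants: 12; 13, vinyl acetate
Product: 14, [(6S,7R,7aS)-1,6,7-trihydroxy-1,6,7,7a-tetrahydrocyclopenta[c]pyran-4,7-diyl]bis(methylene) diacetate
Conditions: Novozym 435 (CAL-B), vinyl acetate, THF, 30 °C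
Reagents that add atoms: vinyl acetate, C=COC(C)=O
Why: Lipase-catalysed transesterification selects the two primary hydroxyls over the secondary allylic, tertiary and hemiacetal OH groups under neutral conditions that the acid-labile dienol ether tolerates.

**Step 10**
Reactants: 14; 15, isovaleric (3-methylbutanoic) anhydride
Product: 16, 10-acetoxyvaltrathydrin, (1S,6S,7R,7aS)-4,7-bis(acetoxymethyl)-7-hydroxy-1,6,7,7a-tetrahydrocyclopenta[c]pyran-1,6-diyl bis(3-methylbutanoate)
Conditions: (iBuCO)2O (2.5 equiv), pyridine, DMAP (cat.), CH2Cl2, −20 → 0 °C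
Reagents that add atoms: isovaleric anhydride, CC(C)CC(=O)OC(=O)CC(C)C
Why: DMAP-catalysed acylation esterifies the secondary allylic 6-OH and the lactol OH while the tertiary 7-OH is inert; the lactol reacts through its favoured equatorial-OH anomer (trans to the C7a–C7 bond, H-1/H-7a trans-diaxial), giving 1S.

## Compound list

1 | 2,5-bis(hydroxymethyl)furan | OCc1ccc(CO)o1 | starting material
2 | (S)-4-hydroxy-4-(hydroxymethyl)cyclopent-2-en-1-one | O=C1C=C[C@](O)(CO)C1 | intermediate
3 | 2,2-dimethoxypropane | COC(C)(C)OC | starting material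
4 | (5S)-2,2-dimethyl-1,3-dioxaspiro[4.4]non-8-en-7-one | O=C1C=C[C@]2(COC(C)(C)O2)C1 | intermediate
5 | trimethyl orthoformate | COC(OC)OC | starting material
6 | (5R,6S)-6-(dimethoxymethyl)-2,2-dimethyl-1,3-dioxaspiro[4.4]non-8-en-7-one | O=C1C=C[C@]2(COC(C)(C)O2)[C@H]1C(OC)OC | intermediate
7 | methyl 3,3-dimethoxypropanoate | COC(=O)CC(OC)OC | starting material
8 | methyl 2-[6-(dimethoxymethyl)-7-hydroxy-2,2-dimethyl-1,3-dioxaspiro[4.4]non-8-en-7-yl]-3,3-dimethoxypropanoate (ring centres as in 6) | COC(=O)C(C(OC)OC)C1(O)C=C[C@]2(COC(C)(C)O2)[C@H]1C(OC)OC | intermediate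
9 | methyl 2-[6-(dimethoxymethyl)-2,2-dimethyl-9-oxo-1,3-dioxaspiro[4.4]non-7-en-7-yl]-3,3-dimethoxypropanoate (ring centres as in 6) | COC(=O)C(C(OC)OC)C1=CC(=O)[C@]2(COC(C)(C)O2)[C@H]1C(OC)OC | intermediate
10 | methyl (7R,7aS)-1,7-dihydroxy-7-(hydroxymethyl)-6-oxo-1,6,7,7a-tetrahydrocyclopenta[c]pyran-4-carboxylate | COC(=O)C1=COC(O)[C@H]2C1=CC(=O)[C@]2(O)CO | intermediate
11 | methyl (6S,7R,7aS)-1,6,7-trihydroxy-7-(hydroxymethyl)-1,6,7,7a-tetrahydrocyclopenta[c]pyran-4-carboxylate | COC(=O)C1=COC(O)[C@H]2C1=C[C@H](O)[C@]2(O)CO | intermediate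
12 | (6S,7R,7aS)-4,7-bis(hydroxymethyl)-1,6,7,7a-tetrahydrocyclopenta[c]pyran-1,6,7-triol | OCC1=COC(O)[C@H]2C1=C[C@H](O)[C@]2(O)CO | intermediate
13 | vinyl acetate | C=COC(C)=O | starting material
14 | [(6S,7R,7aS)-1,6,7-trihydroxy-1,6,7,7a-tetrahydrocyclopenta[c]pyran-4,7-diyl]bis(methylene) diacetate | CC(=O)OCC1=COC(O)[C@H]2C1=C[C@H](O)[C@]2(O)COC(C)=O | intermediate
15 | isovaleric anhydride | CC(C)CC(=O)OC(=O)CC(C)C | starting material
16 | 10-acetoxyvaltrathydrin | CC(=O)OCC1=CO[C@@H](OC(=O)CC(C)C)[C@H]2C1=C[C@H](OC(=O)CC(C)C)[C@]2(O)COC(C)=O | target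

## Summary

Total steps: 10. Longest linear sequence: 10 (fully linear from 1).

Steps most likely to fail, each with a fallback that changes the approach:

1. **Step 1 (catalytic asymmetric Piancatelli).** Enantiocontrol is unproven and the furan can polymerise under acid. Fallback: run the known uncatalysed thermal rearrangement (H2O, 150–180 °C) to rac-2 and obtain the S series by lipase-mediated kinetic resolution (acylation of the primary alcohol), i.e. resolution instead of asymmetric catalysis.
2. **Step 4 (1,2-addition to the hindered, enolisable, α′-branched enone).** Enolisation or loss of methanol may win. Fallback: replace carbonyl addition/transposition (steps 4–5) by cross-coupling: Tsuji–Wacker oxidation of enone 6 to the cyclopentane-1,3-dione, triflation at the oxygen remote from the spiro centre, and Stille coupling with methyl (E)-3-methoxy-2-(tributylstannyl)acrylate to give the same C6-keto dienone, then step 6.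
3. **Step 8 (ester reduction next to a ring-opening-prone lactol, giving the labile pentaol 12).** Over-reduction at C1 or decomposition is possible. Fallback: bring the C4 substituent in at the alcohol oxidation level, e.g. the cross-coupling route above with a 2-stannyl-3-methoxyallyl silyl ether partner, so that no late ester reduction is needed and only fluoride desilylation precedes the acylations.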